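**Plan**
- Enabling feature: in ring C of unit 1 (O1, C2, C3, C4, C4a, C8a) and in the doubly primed ring C of unit 2, the ether bond (O1–C2, O1''–C2'') lies β to the ring ketone (C4, C4''). Both pyranones can therefore open by retro-oxa-Michael while the central C3–C3'' bond stays intact.
- Retrosynthesis: remove the O-protecting groups, then cut O1–C2 and O1''–C2'' to reach an (E,E)-2,3-diaroyl-1,4-bis(4-methoxyphenyl)buta-1,3-diene diphenol. Next cut the acyl–aryl bonds C4–C4a and C4''–C4a'' to reach bis(4-methoxybenzylidene)succinic anhydride and two aryllithiums. Finally cut both C2=C3 alkenes to reach dimethyl succinate and 4-methoxybenzaldehyde.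
- Forward order: a twofold Stobbe condensation builds the chain C2–C3–C3''–C2''. Ring A of unit 1 is attached by opening the symmetric anhydride, and ring A of unit 2 by acylation with the derived ester. One ortho phenol per ketone is then unmasked, both C rings close in one operation, and deprotection ends the route.
- Stereochemistry: the (E,E) geometry comes from the Stobbe elimination. C2 and C2'' (both S) are set by a chiral amine–thiourea catalyst. C3 and C3'' (both R) follow by protonation and equilibration to the 2,3-trans diequatorial arrangement of each ring.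

Key step: step 8

Assumptions: 1,3,5-tris(benzyloxy)benzene is taken as a catalogue compound (otherwise phloroglucinol, BnBr, K2CO3, DMF). The dihydroquinidine-derived thiourea is assumed to give the 2S,2''S series; if a test run shows the opposite sense, its dihydroquinine-derived pseudoenantiomer is used with nothing else changed.

Step 1
Reactants: 1 dimethyl succinate; 2 4-methoxybenzaldehyde (2.2 equiv)
Product: 4 (2E,3E)-2,3-bis(4-methoxybenzylidene)succinic acid, via Stobbe half-ester 3 (not isolated)
Conditions: KOt-Bu (2.5 equiv), t-BuOH, reflux; then 2 M HCl; recrystallisation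
Reagents that add atoms: none
Why: Twofold Stobbe condensation, in which each succinate carbanion adds to the aldehyde, the alkoxide lactonises onto the γ-ester, and E1cB opening of the paraconic ester gives a carboxylate plus an alkene whose aryl group lies trans to its own carboxyl, so bis(arylidene)succinic acids form as the (E,E) isomers.

Step 2
Reactants: 4 (2E,3E)-2,3-bis(4-methoxybenzylidene)succinic acid
Product: 5 (3E,4E)-3,4-bis(4-methoxybenzylidene)dihydrofuran-2,5-dione (di-p-anisyl fulgide)
Conditions: AcCl, CH2Cl2, reflux, dark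
Reagents that add atoms: none
Why: Cyclodehydration of a 1,4-diacid through its mixed acetic anhydride is the standard entry to diaryl fulgides and should leave the (E,E) geometry untouched when light and strong heating are excluded.

Step 3
Reactants: 6 1,3,5-tris(benzyloxy)benzene
Product: 7 2-bromo-1,3,5-tris(benzyloxy)benzene
Conditions: NBS (1.0 equiv), CH2Cl2, −78 → 0 °C
Reagents that add atoms: N-bromosuccinimide, O=C1CCC(=O)N1Br
Why: Electrophilic aromatic bromination of a phloroglucinol triether whose three free ring positions are equivalent, so one equivalent of NBS at low temperature can give only one monobromide.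

Step 4
Reactants: 7 2-bromo-1,3,5-tris(benzyloxy)benzene; 5 (3E,4E)-3,4-bis(4-methoxybenzylidene)dihydrofuran-2,5-dione
Product: 9 (2E,3E)-2-(4-methoxybenzylidene)-4-(4-methoxyphenyl)-3-[2,4,6-tris(benzyloxy)benzoyl]but-3-enoic acid, via 2,4,6-tris(benzyloxy)phenyllithium 8 (not isolated)
Conditions: 7, n-BuLi (1.0 equiv), THF, −78 °C; cannulated into 5, THF, −78 °C; then 1 M HCl
Reagents that add atoms: none
Why: Bromine–lithium exchange followed by acyl substitution on a cyclic anhydride, where the two carbonyls of 5 are equivalent, the first addition releases a carboxylate inert to organolithiums, and the new di-ortho-substituted aryl ketone is too hindered for a second addition, so the symmetric core is desymmetrised.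

Step 5
Reactants: 9 (2E,3E)-2-(4-methoxybenzylidene)-4-(4-methoxyphenyl)-3-[2,4,6-tris(benzyloxy)benzoyl]but-3-enoic acid
Product: 10 methyl (2E,3E)-2-(4-methoxybenzylidene)-4-(4-methoxyphenyl)-3-[2,4,6-tris(benzyloxy)benzoyl]but-3-enoate
Conditions: MeI, K2CO3, DMF, rt, dark
Reagents that add atoms: iodomethane, CI
Why: SN2 O-alkylation of the carboxylate needs no activation of the crowded acyl carbon and traps the open-chain form of the γ-keto acid as its normal methyl ester.

Step 6
Reactants: 11 1,3,5-trimethoxybenzene; 10 methyl (2E,3E)-2-(4-methoxybenzylidene)-4-(4-methoxyphenyl)-3-[2,4,6-tris(benzyloxy)benzoyl]but-3-enoate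
Product: 13 (2E,3E)-2,3-bis(4-methoxybenzylidene)-1-[2,4,6-tris(benzyloxy)phenyl]-4-(2,4,6-trimethoxyphenyl)butane-1,4-dione, via 2,4,6-trimethoxyphenyllithium 12 (not isolated)
Conditions: 11, n-BuLi, THF, 0 °C → rt; then 10, THF, −78 → 0 °C; then 0.5 M HCl
Reagents that add atoms: none
Why: Directed ortho-lithiation between two methoxy groups followed by nucleophilic acyl substitution on the ester, where 10 has no enolisable hydrogen, its existing ketone is shielded by two ortho benzyloxy groups and a branched alkenyl carbon against a di-ortho-substituted aryllithium, and the new ketone is equally protected from over-addition.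

Step 7
Reactants: 13 (2E,3E)-2,3-bis(4-methoxybenzylidene)-1-[2,4,6-tris(benzyloxy)phenyl]-4-(2,4,6-trimethoxyphenyl)butane-1,4-dione
Product: 15 (2E,3E)-1-[2,4-bis(benzyloxy)-6-hydroxyphenyl]-4-(2-hydroxy-4,6-dimethoxyphenyl)-2,3-bis(4-methoxybenzylidene)butane-1,4-dione, via bis(dichloroboryl) chelate 14 (not isolated)
Conditions: BCl3 (2.2 equiv), CH2Cl2, −78 → 0 °C; cold pH 7 phosphate buffer; dark
Reagents that add atoms: none
Why: Chelation-directed aryl ether cleavage, in which BCl3 binds each ketone oxygen and a neighbouring ortho ether oxygen, chloride removes that benzyl or methyl group, and the resulting six-membered boron chelate ties up the reagent and holds the aryloxide away from the enone, so one equivalent per ketone should free exactly one ortho phenol per ring without premature ring closure.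

Step 8
Reactants: 15 (2E,3E)-1-[2,4-bis(benzyloxy)-6-hydroxyphenyl]-4-(2-hydroxy-4,6-dimethoxyphenyl)-2,3-bis(4-methoxybenzylidene)butane-1,4-dione
Product: 18 (2S,3R,2''S,3''R)-5,7-bis(benzyloxy)-5'',7''-dimethoxy-2,2''-bis(4-methoxyphenyl)-3,3''-bichroman-4,4''-dione, via unit-1-closed monoflavanone 16 (not isolated), via unit-2-closed monoflavanone 17 (not isolated)
Conditions: 9-amino-9-deoxy-epi-dihydroquinidine N-[3,5-bis(trifluoromethyl)phenyl]thiourea (20 mol %), toluene, 4 Å MS, −25 → 0 °C, dark; short silica plug
Reagents that add atoms: none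
Why: The quinuclidine nitrogen deprotonates a chelated 2'-phenol while the thiourea N–H pair holds the carbonyl oxygens of the 1,4-dione, the phenoxide adds to the benzylidene carbon of its own enone, the enol is protonated at C3 by the ammonium ion, and the same events on the second enone carry 16 or 17 on to 18. The closest known reaction is the amine–thiourea-catalysed enantioselective intramolecular oxa-Michael cyclisation of α-substituted 2'-hydroxychalcones to flavanones, here run twice in one flask. Ring C of unit 1 (bond O1–C2) and ring C of unit 2 (bond O1''–C2'') each close in the 6-endo-trig mode, the only alternative, attack on the benzylidene carbon of the other enone, being a disfavoured seven-membered closure. C2 and C2'' are controlled by the catalyst, which presents the same enantioface of each (E)-benzylidene carbon to its phenoxide, whereas C3 and C3'' are controlled thermodynamically, because both stay enolisable under the amine and settle in the 2,3-trans diequatorial arrangement, which for 2S,2''S means 3R,3''R. The step needs catalyst control to outweigh the uncatalysed closure and the bias of the first-formed ring: the two enones are cross-conjugated through the twisted C3–C3'' bond and react independently, the 6'-ethers leave one nucleophilic phenol per ketone and avoid the spontaneous closure typical of 2',6'-dihydroxychalcones, and the α-branch forces each enone into the s-trans conformation needed for closure and makes the closed form the energy minimum, so retro-Michael should be slow at low temperature. A mismatched second closure ends in the unlike diastereomer, which chromatography removes, and this should raise the enantiomeric purity of 18.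

Step 9
Reactants: 18 (2S,3R,2''S,3''R)-5,7-bis(benzyloxy)-5'',7''-dimethoxy-2,2''-bis(4-methoxyphenyl)-3,3''-bichroman-4,4''-dione
Product: 20 ruixianglangdusu B, (2S,3R,2''S,3''R)-5,7,5''-trihydroxy-7''-methoxy-2,2''-bis(4-methoxyphenyl)-3,3''-bichroman-4,4''-dione, via tris(dichloroboryl) ether 19 (not isolated)
Conditions: BCl3 (6 equiv), pentamethylbenzene (6 equiv), CH2Cl2, −78 → 0 °C; ice-water
Reagents that add atoms: none
Why: BCl3 with pentamethylbenzene as a non-basic benzyl-cation trap is an established low-temperature aryl benzyl ether cleavage, BCl3 also removes the 5''-methyl ether peri to C4''=O through its boron chelate while the unchelated 7''- and anisyl methyl ethers stay, and no base is present that could enolise C3/C3'' or open the rings.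

**Compound list**
1 | dimethyl succinate | COC(=O)CCC(=O)OC | starting material
2 | 4-methoxybenzaldehyde | COc1ccc(C=O)cc1 | starting material
3 | (E)-3-(methoxycarbonyl)-4-(4-methoxyphenyl)but-3-enoic acid (Stobbe half-ester, present as its potassium salt) | COC(=O)/C(CC(=O)O)=C/c1ccc(OC)cc1 | intermediate
4 | (2E,3E)-2,3-bis(4-methoxybenzylidene)succinic acid | COc1ccc(/C=C(/C(=O)O)C(=C/c2ccc(OC)cc2)\C(=O)O)cc1 | intermediate
5 | (3E,4E)-3,4-bis(4-methoxybenzylidene)dihydrofuran-2,5-dione | COc1ccc(/C=C2/C(=O)OC(=O)/C2=C/c2ccc(OC)cc2)cc1 | intermediate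
6 | 1,3,5-tris(benzyloxy)benzene | c1ccc(COc2cc(OCc3ccccc3)cc(OCc3ccccc3)c2)cc1 | starting material
7 | 2-bromo-1,3,5-tris(benzyloxy)benzene | Brc1c(OCc2ccccc2)cc(OCc2ccccc2)cc1OCc1ccccc1 | intermediate
8 | 2,4,6-tris(benzyloxy)phenyllithium | [Li]c1c(OCc2ccccc2)cc(OCc2ccccc2)cc1OCc1ccccc1 | intermediate
9 | (2E,3E)-2-(4-methoxybenzylidene)-4-(4-methoxyphenyl)-3-[2,4,6-tris(benzyloxy)benzoyl]but-3-enoic acid | COc1ccc(/C=C(/C(=O)c2c(OCc3ccccc3)cc(OCc3ccccc3)cc2OCc2ccccc2)C(=C/c2ccc(OC)cc2)\C(=O)O)cc1 | intermediate
10 | methyl ester of 9 | COc1ccc(/C=C(/C(=O)c2c(OCc3ccccc3)cc(OCc3ccccc3)cc2OCc2ccccc2)C(=C/c2ccc(OC)cc2)\C(=O)OC)cc1 | intermediate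
11 | 1,3,5-trimethoxybenzene | COc1cc(OC)cc(OC)c1 | starting material
12 | 2,4,6-trimethoxyphenyllithium | [Li]c1c(OC)cc(OC)cc1OC | intermediate
13 | (2E,3E)-2,3-bis(4-methoxybenzylidene)-1-[2,4,6-tris(benzyloxy)phenyl]-4-(2,4,6-trimethoxyphenyl)butane-1,4-dione | COc1ccc(/C=C(/C(=O)c2c(OCc3ccccc3)cc(OCc3ccccc3)cc2OCc2ccccc2)C(=C/c2ccc(OC)cc2)\C(=O)c2c(OC)cc(OC)cc2OC)cc1 | intermediate
14 | bis(O-dichloroboryl) derivative of 15 (each boron also chelated by the adjacent ketone oxygen; dative bonds not drawn) | COc1ccc(/C=C(/C(=O)c2c(OB(Cl)Cl)cc(OCc3ccccc3)cc2OCc2ccccc2)C(=C/c2ccc(OC)cc2)\C(=O)c2c(OB(Cl)Cl)cc(OC)cc2OC)cc1 | intermediate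
15 | (2E,3E)-1-[2,4-bis(benzyloxy)-6-hydroxyphenyl]-4-(2-hydroxy-4,6-dimethoxyphenyl)-2,3-bis(4-methoxybenzylidene)butane-1,4-dione | COc1ccc(/C=C(/C(=O)c2c(O)cc(OCc3ccccc3)cc2OCc2ccccc2)C(=C/c2ccc(OC)cc2)\C(=O)c2c(O)cc(OC)cc2OC)cc1 | intermediate
16 | (2S,3R)-5,7-bis(benzyloxy)-3-[(E)-1-(2-hydroxy-4,6-dimethoxybenzoyl)-2-(4-methoxyphenyl)vinyl]-2-(4-methoxyphenyl)chroman-4-one | COc1ccc([C@H]2Oc3cc(OCc4ccccc4)cc(OCc4ccccc4)c3C(=O)[C@@H]2C(=C/c2ccc(OC)cc2)\C(=O)c2c(O)cc(OC)cc2OC)cc1 | intermediate
17 | (2S,3R)-3-[(E)-1-[2,4-bis(benzyloxy)-6-hydroxybenzoyl]-2-(4-methoxyphenyl)vinyl]-5,7-dimethoxy-2-(4-methoxyphenyl)chroman-4-one | COc1ccc(/C=C(/C(=O)c2c(O)cc(OCc3ccccc3)cc2OCc2ccccc2)[C@H]2C(=O)c3c(OC)cc(OC)cc3O[C@@H]2c2ccc(OC)cc2)cc1 | intermediate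
18 | (2S,3R,2''S,3''R)-5,7-bis(benzyloxy)-5'',7''-dimethoxy-2,2''-bis(4-methoxyphenyl)-3,3''-bichroman-4,4''-dione | COc1ccc([C@H]2Oc3cc(OCc4ccccc4)cc(OCc4ccccc4)c3C(=O)[C@@H]2[C@H]2C(=O)c3c(OC)cc(OC)cc3O[C@@H]2c2ccc(OC)cc2)cc1 | intermediate
19 | 5,7,5''-tris(O-dichloroboryl) derivative of 20 (dative bonds not drawn) | COc1ccc([C@H]2Oc3cc(OB(Cl)Cl)cc(OB(Cl)Cl)c3C(=O)[C@@H]2[C@H]2C(=O)c3c(OB(Cl)Cl)cc(OC)cc3O[C@@H]2c2ccc(OC)cc2)cc1 | intermediate
20 | ruixianglangdusu B, (2S,3R,2''S,3''R) | COc1ccc([C@H]2Oc3cc(O)cc(O)c3C(=O)[C@@H]2[C@H]2C(=O)c3c(O)cc(OC)cc3O[C@@H]2c2ccc(OC)cc2)cc1 | target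

**Step count**
Total steps: 9. Longest linear sequence: 8 (steps 1, 2, 4, 5, 6, 7, 8, 9). Step 3 is a one-step side branch.

**Steps most likely to fail**

**Step 8.**
- What may go wrong:
  - Enantioface discrimination at one or both benzylidene carbons may be weak.
  - The first-formed ring may override the catalyst in the second closure.
  - An uncatalysed closure may compete.
  - The intermediate dienolate may be protonated at the far benzylic carbon, which moves the remaining alkene to C3=C3''.
  - Ring opening and re-closure may erode the stereochemistry.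
- Fallback (sets out from 15, returns at 18): both rings are closed without chiral control by the classical chalcone–flavanone isomerisation (NaOAc, EtOH, reflux). This runs under thermodynamic control and should favour the trans,trans series. The like-configured racemate is isolated by crystallisation or chromatography. It consists of 18 and its mirror image, the (2R,3S,2''R,3''S)-biflavanone F1. The two are separated by preparative chromatography on a polysaccharide-carbamate chiral phase. Resubmitting F1 to the NaOAc conditions should re-racemise it through ring opening and closure, so it can be recycled.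

**Step 6.**
- What may go wrong:
  - Acyl substitution at the crowded enoate may be sluggish.
  - Conjugate addition or attack on the existing ketone may compete.
  - The benzyl ethers may be metalated on warming.
- Fallback (sets out from 9, returns at 13): the second aryl group is added at the aldehyde oxidation level, where an enal is far more electrophilic than the shielded ketone. Acid 9 is activated with isobutyl chloroformate and N-methylmorpholine (THF, −15 °C) as the isobutyl carbonic mixed anhydride F2. This is reduced in the same flask with NaBH4 to the hydroxy ketone F3. MnO2 (CH2Cl2) oxidises the allylic alcohol to the keto aldehyde F4. Aryllithium 12 adds 1,2 to the aldehyde at −78 °C to give the carbinol F5, as both epimers at a centre that is erased next. Dess–Martin periodinane (NaHCO3, CH2Cl2) then gives 13.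

**Step 4.**
- What may go wrong:
  - Conjugate or double addition to the bis-alkylidene anhydride may occur.
  - The fulgide may be poorly soluble at −78 °C.
  - Ring–chain tautomerism of the keto acid may complicate isolation.
- Fallback (sets out from 5, returns at 10, skipping 9): the anhydride is desymmetrised with an oxygen nucleophile instead of a carbon one. Methanolysis of 5 (MeOH, cat. DMAP, CH2Cl2) gives the monomethyl half-ester F6. Oxalyl chloride with cat. DMF (CH2Cl2, 0 °C) converts its free acid into the acid chloride F7. Aryllithium 8, made from 7 as in step 4, is acylated by F7 at −78 °C. The acid chloride reacts far faster than the ester, so 10 forms directly.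

**Further compounds**
F1 | step 8 | (2R,3S,2''R,3''S)-5,7-bis(benzyloxy)-5'',7''-dimethoxy-2,2''-bis(4-methoxyphenyl)-3,3''-bichroman-4,4''-dione (mirror image of 18) | COc1ccc([C@@H]2Oc3cc(OCc4ccccc4)cc(OCc4ccccc4)c3C(=O)[C@H]2[C@@H]2C(=O)c3c(OC)cc(OC)cc3O[C@H]2c2ccc(OC)cc2)cc1
F2 | step 6 | isobutyl carbonic mixed anhydride of 9 | COc1ccc(/C=C(/C(=O)c2c(OCc3ccccc3)cc(OCc3ccccc3)cc2OCc2ccccc2)C(=C/c2ccc(OC)cc2)\C(=O)OC(=O)OCC(C)C)cc1
F3 | step 6 | (2E,3E)-3-(hydroxymethyl)-2-(4-methoxybenzylidene)-4-(4-methoxyphenyl)-1-[2,4,6-tris(benzyloxy)phenyl]but-3-en-1-one | COc1ccc(/C=C(/C(=O)c2c(OCc3ccccc3)cc(OCc3ccccc3)cc2OCc2ccccc2)C(=C/c2ccc(OC)cc2)\CO)cc1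
F4 | step 6 | (2E,3E)-2-(4-methoxybenzylidene)-4-(4-methoxyphenyl)-3-[2,4,6-tris(benzyloxy)benzoyl]but-3-enal | COc1ccc(/C=C(/C(=O)c2c(OCc3ccccc3)cc(OCc3ccccc3)cc2OCc2ccccc2)C(=C/c2ccc(OC)cc2)\C=O)cc1
F5 | step 6 | (2E,3E)-4-hydroxy-2,3-bis(4-methoxybenzylidene)-1-[2,4,6-tris(benzyloxy)phenyl]-4-(2,4,6-trimethoxyphenyl)butan-1-one (carbinol centre unassigned) | COc1ccc(/C=C(/C(=O)c2c(OCc3ccccc3)cc(OCc3ccccc3)cc2OCc2ccccc2)C(=C/c2ccc(OC)cc2)\C(O)c2c(OC)cc(OC)cc2OC)cc1
F6 | step 4 | (2E,3E)-3-(methoxycarbonyl)-2-(4-methoxybenzylidene)-4-(4-methoxyphenyl)but-3-enoic acid | COc1ccc(/C=C(/C(=O)O)C(=C/c2ccc(OC)cc2)\C(=O)OC)cc1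
F7 | step 4 | methyl (2E,3E)-3-(chlorocarbonyl)-2-(4-methoxybenzylidene)-4-(4-methoxyphenyl)but-3-enoate | COc1ccc(/C=C(/C(=O)Cl)C(=C/c2ccc(OC)cc2)\C(=O)OC)cc1
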